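(All runs were computed for an exercise, and the scatter is random.)

The closed, stirred flask starts with its substrate undissolved, and what counts is the target standing at the end.

| flask | solid substrate | partner | protic impurity | temperature | remark | time |
|---|---|---|---|---|---|---|
| blue | 1 mM | 2 mM | 0.20 mM | 95 °C | run made earlier |  |
| south-east | 1.0 mM | 2.00 mM | 0.100 mM |  | at 110 °C until 1.0 min, from then on at 95 °C | 5.0 min |
| north-east | 1.0 mM | 2.00 mM | 0.100 mM | 95 °C |  | 5.0 min |
| east | 1.0 mM | 2.00 mM | 0.100 mM | 110 °C |  | 5.0 min |

blue run (percent of the solid substrate charged)

| time / s | target / % |
|---|---|
| 12.0 | 0.1 |
| 30.0 | 3.8 |
| 60.0 | 19.1 |
| 90.0 | 41.6 |

(readings scatter by 1 percentage point)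

- target is meant together with its crystals
- solid, in amounts per volume of the solution: solid substrate, crystals
- the numbers in the tables scatter by 1 percentage point (one standard deviation)
- candidate steps: starting material <-> open intermediate; 2 second intermediate -> homo product; crystals <-> target; solid substrate <-> starting material; open intermediate + second intermediate -> target; partner + protic impurity -> quenched reagent; partner -> second intermediate
- at the start none of the solid substrate is in solution
- what has only dissolved of solid substrate counts as not reacted
- the earlier runs do not show what temperature does; that part of a forecast is a guess
- no earlier run changes the charge of protic impurity; that part of a forecast is a guess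

1. the best flask by amount of target, in percent of the solid substrate charged; "all alike" if 1.5 percentage points covers them all (south-east / north-east / east / all alike)
2. amount of target at the end, in percent of the solid substrate charged, south-east
3. amount of target at the end, in percent of the solid substrate charged, north-east
4. amount of target at the end, in percent of the solid substrate charged, east

I take the solid substrate as the limiting reagent. In the blue run, partner less protic impurity leaves 1.80 mM against 1 mM of solid substrate, so I assume that second intermediate stands in excess. On that assumption the concentration that sets the order late in the run is the share not yet target, and I treat the tail as pseudo-first-order; homo-coupling uses second intermediate too, so this is a rough estimate. Two times remain to be compared.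

The blue run shows a hold-up early, with 0.1% at 12.0 s, so I read the first time from its last two readings: 63.8 s for the tail half-life, the time in which the share not yet target halves. This is a reading and carries their scatter. The second time is what remains after the last reading, 210 s. Their ratio is 3.29 half-lives, so the 58.4% still open at 90.0 s shrinks and I expect 94.0% of target in north-east, taking the smaller charge of protic impurity as a guess to change little. The temperature effect is also a guess: I suppose that heat shortens the half-life, and so I rank east first, then south-east, then north-east.

The forecast gives 86% for south-east, 88% for north-east and 83% for east, with north-east best, lower than my figure for north-east, holding that “end values depend on selectivity, not on time”.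

South-east gives 93.8%, north-east 93.5% and east 97.9%, so east is best.

    starting material ⇌ open intermediate (K = 2.40, k = 0.0720 /s, Ea = 86.0 kJ/mol, ΔH = −15.0 kJ/mol)
    2 second intermediate → homo product (k = 2.10 /M/s, Ea = 54.0 kJ/mol)
    crystals ⇌ target, rate k3*(cs3 - [target]) while solid is left; crystals form when [target] > cs3 (solubility = 0.580 mM, k = 1.20 /s)
    solid substrate ⇌ starting material, rate k4*(cs4 - [starting material]) while solid is left; crystals form when [starting material] > cs4 (solubility = 0.860 mM, k = 0.0270 /s)
    open intermediate + second intermediate → target (k = 45.0 /M/s, Ea = 44.0 kJ/mol)
    partner + protic impurity → quenched reagent (k = 220 /M/s, Ea = 50.0 kJ/mol)
    partner → second intermediate (k = 0.0910 /s, Ea = 97.0 kJ/mol)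
    (constants at 110 °C)

In north-east, second intermediate falls from 0.833 mM at 2.50 min to 0.516 mM at 5.00 min, so it does not stay constant as I assumed, and the tail is not truly first order. Reckoned as an average over the interval in east, from 66.6% of target at 80 s to 97.9% at 5.0 min, the tail half-life is 55.5 s, shorter than the 63.8 s read from the blue run.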